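## Structural features

The target 16 is a 1-benzofuran-2,6-dione: a six-membered carbocycle (ring A: C3a, C4, C5, C6, C7, C7a) fused along the C3a–C7a bond to a five-membered unsaturated lactone (ring B: O1, C2, C3, C3a, C7a). Ring A is not an arene but a fully substituted para-quinone methide. C6 is a carbonyl, C4=C5 and C7=C7a are ring double bonds, and the exocyclic C3a=C3 bond carries the 4-hydroxyphenyl group and the lactone carbonyl C2. Phenyl groups sit on C4 and C7 and a methoxy group on C5. There is no stereocenter in the target, so no stereocenters stand next to each other; the only stereogenic carbon on the route is the diarylmethine carbon that later becomes trigonal C3. The fragile groups are the enol lactone (O1–C2, open to base and alcoholysis), the electrophilic methide carbon C3, the vinylogous ester at C5 and the free phenol, which is oxidisable and conjugated to the C6 carbonyl through C3=C3a and C7a=C7. The real difficulty is a hexasubstituted ring A that carries three different oxygen functions (acyloxy at C7a, carbonyl at C6, methyl ether at C5) between two phenyl groups, at the correct oxidation level. The key step uses the fact that O5 and O6 are a masked catechol. In its ortho-quinone, C7a is the β-carbon of the C6 enone and the only ring carbon bearing hydrogen, while the carboxyl carbon C2 hangs from C3 on the neighbouring C3a. A carboxylate oxygen therefore reaches C7a through a five-membered transition state and becomes O1.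

## Logic of the disconnections

16 ⇒ 15. The methyl ether at C5 is cut (the C5–OCH3 linkage). In 15 the 5-hydroxyl is the OH of a vinylogous carboxylic acid (C5=C4–C3a=C3–C2=O), and no neutral tautomer places the hydrogen on O6, so only O5 can be etherified on ring A. The gain is that both ring A oxygens may be free at the earlier stage, which allows a symmetrical catechol. The demand is that the forward step distinguishes the 5-hydroxyl from the phenol and does not open the lactone.

15 ⇒ 11. The O1–C7a bond is cut and four hydrogens are returned (to O5, O6, C3 and C7a). This removes ring B and the quinone methide at once and leaves an aromatic catechol carrying a diarylacetic acid, with one stereocenter that is of no consequence. The precursor 11 is deliberately kept free of protecting groups: the carboxyl group must be free to act as nucleophile and the catechol must be free to be oxidised. The demand is an oxidant that takes the catechol and not the monohydric phenol, delivers four oxidation equivalents without going further, and lets the carboxylate add at C7a on the way through 12, 13 and 14.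

11 ⇒ 8 + 9. The C3–C3a bond is cut. C3a lies para to a hydroxyl of 8, whose two free ring carbons are equivalent by symmetry and whose ortho positions are blocked. Fragment 9 brings C2, C3 and the hydroxyaryl ring in one commercial piece and ionises readily (through 10). The gain is a convergent union of two fragments of similar size. The demand is monoalkylation, and capture of the cation by 8 faster than by a second molecule of 9.

8 ⇒ 6. The two O–CH3 bonds are cut. The methyl ethers protect the catechol through the organometallic steps. The demand is complete cleavage without harm to the terphenyl.

6 ⇒ 3 + 4. The C4–phenyl and C7–phenyl bonds are cut. They are identical, so one twofold cross-coupling (through 5) makes both. The demand is coupling next to a methoxy group, twice.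

3 ⇒ 1. The two C–Br bonds are cut. Each methoxy group of 1 directs metalation to its own ortho position (through 2), which fixes the 3,6-pattern. The demand is a second metalation of a ring that is already lithiated.

## Other disconnections considered

Alternative 1: The cut runs through ring A itself, at C3a–C7a, and traces the six-membered ring back to a four-membered ring made from a squaric ester.
- Forward key step: heating the cyclobutenone A1 should open it in a conrotatory 4π step (methoxy outward, 1-phenylvinyl inward) to a dienylketene. Its 6π electrocyclisation joins the ketene carbon (future C7a) to the vinyl terminus (future C3a), and tautomerisation would give the phenol A2.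
- In its favour: the three ring A oxygens arrive differentiated (free OH at C7a, isopropyl ether at C6, methyl ether at C5), so no late selective methylation is needed. The substitution pattern follows from the order of nucleophile additions and not from arene substitution rules.
- Against it here: the step builds ring A only. Ring B, C2, C3 and the hydroxyaryl group must still be attached to the single, flanked free carbon of a pentasubstituted phenol, followed by deprotection and oxidation. A1 itself needs several low-temperature organometallic additions and an O-methylation of a tertiary alkoxide.
- Comparison: on structure it is the better plan for telling O5 from O6, a point the chosen plan settles only in its last step. On mechanism the two are equals in kind: each is a cascade set off by one event (heat or oxidation) with a ring closure that has a single possible regiochemical outcome. On step economy the chosen plan is ahead: it takes ring A from 1 and reaches 16 in six steps, where a route through A2 would need about twice as many.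

Alternative 2: The cut removes O1–C2 and the C3–aryl bond, tracing ring B to an ortho-acyloxybenzil A3 (drawn as its acetate), conceivably made from A2 by acylation at its free carbon.
- Forward key step: K2CO3 in methanol would remove the acetyl group. The C7a phenoxide adds to the far carbonyl to give a five-membered hemiketal alkoxide, and a 1,2-shift of the benzyloxyphenyl group to the neighbouring ketone carbon (benzilic ester rearrangement) would give the 3-hydroxy lactone A4.
- In its favour: ring B and the fully substituted C3 form in one mild operation. A4 is already at the oxidation level of 16, because loss of water across C3 and a freed 6-hydroxyl gives the quinone methide without any oxidant. This is better redox economy than the chosen plan and keeps oxidants away from a free phenol. The methyl ether is in place from the start.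
- Against it here: A3 requires acylation of the one doubly flanked position of A2 by an arylglyoxylyl unit. Methoxide can compete with the phenoxide at the diketone and cause cleavage or an open-chain benzilic ester. Three protecting groups (acetyl, isopropyl, benzyl) must be carried and removed, and ring A must first be made.
- Comparison: on structure both plans close ring B as the strategic event, and the racemic C3 center of A4 is erased later just as that of 11 is, so they are equal on these points. On mechanism the anionic rearrangement avoids the overoxidation risk of the chosen step but adds a migration whose competition with cleavage is open. On step economy the chosen plan is clearly shorter.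

Alternative 3: The cut removes both bonds to C2 (C2–C3 and C2–O1). The lactone carbonyl becomes carbon monoxide and ring B is traced to the ortho-hydroxybenzhydrol A5, conceivable from A2 by ortho-formylation and addition of an aryl nucleophile.
- Forward key step: with Pd(OAc)2, 1,4-bis(diphenylphosphino)butane, an acid cocatalyst and CO, the acid should ionise the benzylic C–O bond. Zerovalent palladium formed in the mixture would give a benzyl complex of divalent palladium, CO inserts, and the phenol oxygen closes the lactone A6.
- In its favour: a convergent (4+1) assembly with the simplest one-carbon unit, a substrate made by ordinary carbonyl addition, the methyl ether already in place, and a metal used catalytically where the chosen step consumes two equivalents of Ag2O. On reagent economy it is the better plan.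
- Against it here: pressurised toxic CO, a benzhydrol hindered on both sides, and an electron-rich diaryl carbinol that under acid can go to an ortho-quinone methide and on to ethers or dimers instead of carbonylating. After A6, two isopropyl ethers must still be cleaved and the leuco lactone oxidised.
- Comparison: on structure, deprotected A6 is the 5-O-methyl analogue of 13 and its final two-electron oxidation is the same event as the second half of step 5, so the plans are equal there, and the alternative is better at placing the methyl group. On mechanism the chosen closure has only one site to attack, whereas the carbonylation must win over several cationic side paths. On step economy the chosen plan is ahead.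

Key step: step 5

Remark on the chemistry: ring atoms are numbered as in 1-benzofuran throughout; 9, 11, 13 and 14 are racemic, and the target is achiral.

## Route

Step 1
Reactants: 1 veratrole (1,2-dimethoxybenzene)
Product: 3 1,4-dibromo-2,3-dimethoxybenzene, via 3,6-dilithioveratrole 2 (not isolated)
Conditions: n-BuLi (3 equiv), TMEDA (3 equiv), hexane, rt to 40 °C; then BrCCl2CCl2Br (2.6 equiv), THF, −78 °C to rt
Reagents that add atoms: 1,2-dibromo-1,1,2,2-tetrachloroethane, BrC(Cl)(Cl)C(Cl)(Cl)Br
Why: Double directed ortho-metalation: each methoxy group delivers n-BuLi/TMEDA to its own free ortho position, so the second lithium enters at C6 and gives 2. Bromine–lithium exchange with the positive-bromine donor then gives 3, the donor collapsing to C2Cl4 and LiBr.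

Step 2
Reactants: 3 1,4-dibromo-2,3-dimethoxybenzene; 4 phenylboronic acid
Product: 6 2,3-dimethoxy-1,4-diphenylbenzene, via 4-bromo-2,3-dimethoxybiphenyl 5 (not isolated)
Conditions: 4 (2.5 equiv), Pd(PPh3)4 (3 mol %), 2 M aq K2CO3, toluene/EtOH, 85 °C
Reagents that add atoms: none
Why: Twofold Suzuki–Miyaura coupling: zerovalent palladium inserts into each C–Br bond in turn, with 5 as the monocoupled stage. The methoxy groups are inert and the excess of 4 drives the more hindered second coupling.

Step 3
Reactants: 6 2,3-dimethoxy-1,4-diphenylbenzene
Product: 8 3,6-diphenylbenzene-1,2-diol, via 2-bromo-4,7-diphenyl-1,3,2-benzodioxaborole 7 (not isolated)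
Conditions: BBr3 (2.5 equiv), CH2Cl2, −78 °C to rt; then H2O, 0 °C
Reagents that add atoms: none
Why: Lewis acid cleavage of aryl methyl ethers: BBr3 binds the ether oxygens and bromide removes each methyl group as MeBr, leaving the cyclic bromoborole 7. Aqueous work-up hydrolyses 7 to the catechol, and the terphenyl bonds are not affected.

Step 4
Reactants: 8 3,6-diphenylbenzene-1,2-diol; 9 4-hydroxymandelic acid (racemic)
Product: 11 2-(3,4-dihydroxy-2,5-diphenylphenyl)-2-(4-hydroxyphenyl)acetic acid (racemic), via quinone methide acid 10 (not isolated)
Conditions: 8 (1.5 equiv), 9 added in portions, MeSO3H (0.3 equiv), AcOH, 60 °C, N2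
Reagents that add atoms: none
Why: Acid-catalysed Friedel–Crafts hydroxyalkylation (Bistrzycki-type condensation of a mandelic acid with a phenol): 9 loses water to the para-hydroxybenzylic cation (protonated 10), which attacks the electron-rich ring of 8 para to a hydroxyl. Both ortho positions of 8 carry phenyl and its two free carbons are equivalent, so a single regioisomer should form, as a racemate because the cation is planar. The excess of 8 and slow addition of 9 keep the cation from alkylating 9 itself or 11 a second time.

Step 5
Reactants: 11 2-(3,4-dihydroxy-2,5-diphenylphenyl)-2-(4-hydroxyphenyl)acetic acid (racemic)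
Product: 15 xylerythrin [5-hydroxy-3-(4-hydroxyphenyl)-4,7-diphenyl-1-benzofuran-2,6-dione], via ortho-quinone acid 12 (not isolated), via catechol lactone 13 (not isolated), via ortho-quinone lactone 14 (not isolated)
Conditions: Ag2O (2.1 equiv), Na2SO4, dry THF, rt, dark, N2
Reagents that add atoms: none
Why: Ag2O, a mild two-electron oxidant and a base, should take two electrons and two protons from the catechol of 11, the most easily oxidised site, to give the 3,6-diphenyl-ortho-quinone 12 with its acid as the carboxylate. In 12 the carbon that becomes C7a is the β-carbon of the C6 enone and carries the only ring hydrogen; the carboxylate oxygen adds there in a 5-exo-trig oxa-Michael closure that forms O1–C7a and ring B. Enolisation then restores the arene as the catechol lactone 13. The second equivalent of Ag2O oxidises 13, again a catechol, to the ortho-quinone lactone 14. Its C3 hydrogen is doubly benzylic, α to the lactone carbonyl and vinylogous to the C5 carbonyl, and its shift to O5 gives the conjugated hydroxy quinone methide 15. The closest known reaction is the oxidative cyclisation of 3,4-dihydroxyphenylacetic acid through its ortho-quinone to 5,6-dihydroxybenzofuran-2(3H)-one, together with the oxidation of leuco lactones of this pigment class to their quinone methides. No stereocenter is created, since the racemic C3 of 11, 13 and 14 ends trigonal. Regioselectivity is secured because addition at the other β-carbon (C3a) would need a three-membered ring; chemoselectivity rests on the lower oxidation potential of a catechol compared with the 4-hydroxyphenyl ring, on limiting Ag2O to the four oxidation equivalents required, and on excluding water so that the quinone methide tautomer of 12 is not hydrated.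

Step 6
Reactants: 15 xylerythrin
Product: 16 3-(4-hydroxyphenyl)-5-methoxy-4,7-diphenyl-1-benzofuran-2,6-dione (5-O-methylxylerythrin, CNP0282683.0)
Conditions: HCl (ca. 1 M) in dry MeOH, rt to 40 °C
Reagents that add atoms: methanol, CO
Why: Fischer-type etherification of a vinylogous carboxylic acid, as known for 2-hydroxy-1,4-quinones: the protonated dienone adds methanol at C5 and loses water. A phenol is not etherified under these conditions and O6 cannot carry a substituent in any neutral tautomer, so only the 5-methyl ether should form.

## Compound list

1 | veratrole (1,2-dimethoxybenzene) | COc1ccccc1OC | starting material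
2 | 3,6-dilithioveratrole (1,4-dilithio-2,3-dimethoxybenzene) | [Li]c1ccc([Li])c(OC)c1OC | intermediate
3 | 1,4-dibromo-2,3-dimethoxybenzene | COc1c(Br)ccc(Br)c1OC | intermediate
4 | phenylboronic acid | OB(O)c1ccccc1 | starting material
5 | 4-bromo-2,3-dimethoxybiphenyl | COc1c(Br)ccc(-c2ccccc2)c1OC | intermediate
6 | 2,3-dimethoxy-1,4-diphenylbenzene | COc1c(-c2ccccc2)ccc(-c2ccccc2)c1OC | intermediate
7 | 2-bromo-4,7-diphenyl-1,3,2-benzodioxaborole | BrB1Oc2c(-c3ccccc3)ccc(-c3ccccc3)c2O1 | intermediate
8 | 3,6-diphenylbenzene-1,2-diol | Oc1c(-c2ccccc2)ccc(-c2ccccc2)c1O | intermediate
9 | 4-hydroxymandelic acid, racemic | OC(C(=O)O)c1ccc(O)cc1 | starting material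
10 | 2-(4-oxocyclohexa-2,5-dien-1-ylidene)acetic acid | O=C1C=CC(=CC(=O)O)C=C1 | intermediate
11 | 2-(3,4-dihydroxy-2,5-diphenylphenyl)-2-(4-hydroxyphenyl)acetic acid, racemic | OC(=O)C(c1ccc(O)cc1)c1cc(-c2ccccc2)c(O)c(O)c1-c1ccccc1 | intermediate
12 | 2-(3,4-dioxo-2,5-diphenylcyclohexa-1,5-dien-1-yl)-2-(4-hydroxyphenyl)acetic acid, racemic | OC(=O)C(c1ccc(O)cc1)C1=C(c2ccccc2)C(=O)C(=O)C(c2ccccc2)=C1 | intermediate
13 | 5,6-dihydroxy-3-(4-hydroxyphenyl)-4,7-diphenyl-1-benzofuran-2(3H)-one, racemic | O=C1Oc2c(-c3ccccc3)c(O)c(O)c(-c3ccccc3)c2C1c1ccc(O)cc1 | intermediate
14 | 3-(4-hydroxyphenyl)-4,7-diphenyl-1-benzofuran-2,5,6(3H)-trione, racemic | O=C1OC2=C(c3ccccc3)C(=O)C(=O)C(c3ccccc3)=C2C1c1ccc(O)cc1 | intermediate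
15 | xylerythrin, 5-hydroxy-3-(4-hydroxyphenyl)-4,7-diphenyl-1-benzofuran-2,6-dione | OC1=C(c2ccccc2)C2=C(c3ccc(O)cc3)C(=O)OC2=C(c2ccccc2)C1=O | intermediate
16 | 3-(4-hydroxyphenyl)-5-methoxy-4,7-diphenyl-1-benzofuran-2,6-dione | COC1=C(c2ccccc2)C2=C(c3ccc(O)cc3)C(=O)OC2=C(c2ccccc2)C1=O | target

## Step count and least certain steps

Total: 6 steps. Longest linear sequence: 6 steps (1 → 3 → 6 → 8 → 11 → 15 → 16); 4 and 9 enter as purchased.

Step 5 (key step). What may go wrong:
- overoxidation of the product, whose phenol is conjugated to the quinone methide;
- loss of CO2 from the carboxylate of 12, which is a vinylogous β-keto acid, before ring closure;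
- intermolecular coupling of the ortho-quinone.

Fallback, which installs the C7a oxygen before the lactone is closed and keeps only the final oxidation: it sets out from 8 and returns at 13. Oxidation of 8 with Ag2O would give 3,6-diphenylcyclohexa-3,5-diene-1,2-dione F1. Thiele–Winter acetoxylation (Ac2O, catalytic H2SO4) would add acetate at the conjugate position and give 3,6-diphenylbenzene-1,2,4-triyl triacetate F2. Methanolysis (HCl, MeOH) would free 3,6-diphenylbenzene-1,2,4-triol F3. Acid condensation of F3 with 9 under the conditions of step 4 should alkylate the only free carbon, which lies ortho to the new hydroxyl, and lactonise spontaneously to 13. One equivalent of Ag2O then takes 13 to 15.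

Step 4. What may go wrong: self-alkylation and oligomerisation of 9 through its own activated ring, or slow attack at the carbon of 8 that is flanked by phenyl, leading to low conversion or double alkylation.

Fallback, which reverses the polarity of the C3–C3a bond formation: it sets out from 6 and returns at 11, bypassing 8. Bromination of 6 with NBS in MeCN, para to a methoxy group, would give 1-bromo-3,4-dimethoxy-2,5-diphenylbenzene F4. α-Arylation of methyl 2-(4-methoxyphenyl)acetate with F4 (LiN(SiMe3)2, Pd(dba)2, P(t-Bu)3, toluene), catalysed by zerovalent palladium, would give methyl 2-(3,4-dimethoxy-2,5-diphenylphenyl)-2-(4-methoxyphenyl)acetate F5 (racemic). Excess BBr3 in CH2Cl2 would then cleave the three aryl methyl ethers and the methyl ester to give 11.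

Step 1. What may go wrong: incomplete second metalation of the monolithiated ring, so that monobromide accompanies 3 and must be separated.

Fallback, which replaces the dibromide by two successive monometalations with direct arylation: it sets out from 1 and returns at 6, bypassing 3 and step 2. Monolithiation of 1 (n-BuLi, TMEDA), transmetalation with ZnCl2 and Negishi coupling with bromobenzene (Pd(PPh3)4) would give 2,3-dimethoxybiphenyl F6. The same sequence at the one remaining position ortho to a methoxy group would give 6.

Step 6. What may go wrong: acid-catalysed methanolysis of the enol lactone, or reversible addition of methanol to the methide carbon C3, in competition with etherification at C5.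

Fallback, which forms the O5–CH3 bond by O-alkylation instead of exchanging the oxygen at C5: it sets out from 15 and returns at 16. One equivalent of Me3SiCHN2 in toluene/MeOH at 0 °C should methylate the most acidic hydroxyl, the vinylogous acid at C5, under neutral conditions that leave the lactone closed. No new compound lies on this path.

## Further compounds

F1 | step 5 | 3,6-diphenylcyclohexa-3,5-diene-1,2-dione | O=C1C(=O)C(c2ccccc2)=CC=C1c1ccccc1
F2 | step 5 | 3,6-diphenylbenzene-1,2,4-triyl triacetate | CC(=O)Oc1cc(-c2ccccc2)c(OC(C)=O)c(OC(C)=O)c1-c1ccccc1
F3 | step 5 | 3,6-diphenylbenzene-1,2,4-triol | Oc1cc(-c2ccccc2)c(O)c(O)c1-c1ccccc1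
F4 | step 4 | 1-bromo-3,4-dimethoxy-2,5-diphenylbenzene | COc1c(OC)c(-c2ccccc2)c(Br)cc1-c1ccccc1
F5 | step 4 | methyl 2-(3,4-dimethoxy-2,5-diphenylphenyl)-2-(4-methoxyphenyl)acetate, racemic | COC(=O)C(c1ccc(OC)cc1)c1cc(-c2ccccc2)c(OC)c(OC)c1-c1ccccc1
F6 | step 1 | 2,3-dimethoxybiphenyl | COc1cccc(-c2ccccc2)c1OC
F0 | step 6 | none | none
A1 | alternative 1 | 3-isopropoxy-4-methoxy-2-phenyl-4-(1-phenylvinyl)cyclobut-2-en-1-one, racemic | O=C1C(c2ccccc2)=C(OC(C)C)C1(OC)C(=C)c1ccccc1
A2 | alternative 1 | 3-isopropoxy-4-methoxy-2,5-diphenylphenol | COc1c(OC(C)C)c(-c2ccccc2)c(O)cc1-c1ccccc1
A3 | alternative 2 | 2-{2-[4-(benzyloxy)phenyl]-2-oxoacetyl}-5-isopropoxy-4-methoxy-3,6-diphenylphenyl acetate | COc1c(OC(C)C)c(-c2ccccc2)c(OC(C)=O)c(C(=O)C(=O)c2ccc(OCc3ccccc3)cc2)c1-c1ccccc1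
A4 | alternative 2 | 3-[4-(benzyloxy)phenyl]-3-hydroxy-6-isopropoxy-5-methoxy-4,7-diphenyl-1-benzofuran-2(3H)-one, racemic | COc1c(OC(C)C)c(-c2ccccc2)c2OC(=O)C(O)(c3ccc(OCc4ccccc4)cc3)c2c1-c1ccccc1
A5 | alternative 3 | 2-[hydroxy(4-isopropoxyphenyl)methyl]-5-isopropoxy-4-methoxy-3,6-diphenylphenol, racemic | COc1c(OC(C)C)c(-c2ccccc2)c(O)c(C(O)c2ccc(OC(C)C)cc2)c1-c1ccccc1
A6 | alternative 3 | 6-isopropoxy-3-(4-isopropoxyphenyl)-5-methoxy-4,7-diphenyl-1-benzofuran-2(3H)-one, racemic | COc1c(OC(C)C)c(-c2ccccc2)c2OC(=O)C(c3ccc(OC(C)C)cc3)c2c1-c1ccccc1
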